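## The problem

Compound 26 is a 2-hydroxy-1,4-naphthoquinone (rings B and C) whose benzenoid ring B carries four different groups in a row: the peri hydroxyl on C5, a 2,4-dihydroxy-6-methylbenzoyl group (ring A) on C6, a methylene on C7 that ends at C6 of a 4-hydroxy-2-pyrone (ring D), and hydrogen on C8. There is no stereocentre, so the task is regiochemical: the order of the substituents round ring B, and the placing of the quinone hydroxyl on C2, on the side of C8–H and away from the C5 hydroxyl. The diaryl ketone has all four ortho positions occupied (methyl and oxygen on ring A, the C5 oxygen and the C7 arm on ring B). A ketone of this kind is reluctant to form by late acylation or by addition of an aryl metal to a hindered carboxyl derivative, so it should be carried into the step that makes ring B. Five acidic hydroxyls are present, two of them vinylogous acids; the quinone is an oxidant and an electrophile, the pyrone opens under hard nucleophiles and strong base, and the C7 methylene is activated from both sides, so these groups stay masked (methyl ethers, ring C as a trimethoxybenzene) until the last two steps. An open-chain 1,3,5-tricarbonyl unit on the C7 arm would place a nucleophilic carbon six atoms from the aroyl carbonyl and invite aldol closure to an anthracenol, which argues for attaching ring D closed and not growing it on the arm. The feature that opens the molecule is ring B itself: read from C5 to C8 it is a 1-naphthol with an acyl group on the next carbon, a carbon arm on the one after and hydrogen on the last. That is the pattern left when the ester carbon (C5) and the benzylic methyl carbon (C8) of an ortho-toluate are joined across the two carbons (C6, C7) of an aroyl alkyne.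

## Retrosynthesis

**26 from 25.** The five O–CH3 bonds are cut last. Methyl ethers are the only masks that survive every reagent on the way (alkyllithium and amide bases, zinc dust, the Pd(OAc)2 catalyst, (NH4)2Ce(NO3)6), and three of the five sit next to a carbonyl group that assists Lewis-acid cleavage. The precursor 25 is the pentamethyl ether of the target. The forward step must cleave three aryl ethers and two vinylogous esters without harming the quinone or the pyrone.

**25 from 24.** The quinone is traced to a 1,2,4-trimethoxybenzene ring C. Ring C then travels through all the carbanion chemistry as an inert arene, and the position of the C2 oxygen is fixed by the carbon skeleton and not by a late oxygenation. Oxidative demethylation must pick the most electron-rich ring. Should some ortho-quinone form instead of the para-quinone, it is the methyl ether of the same hydroxyquinone tautomeric system and converges on 26.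

**24 from 17 and 22.** The bond between the C7 methylene and pyrone C6 is cut. The neighbouring cut, growing ring D from an arylacetyl unit through a tricarbonyl chain, would create the aldol hazard named above. A cut at the ring B–CH2 bond would require a halide on C7 that the annulation cannot deliver. The benzylic chloride 17 lacks ring D entirely and 22 is a five-carbon heterocycle. The forward reaction asks for a benzylic zinc reagent (23) that tolerates the diaryl ketone and for coupling at the C6 chloride of the pyrone, catalysed by Pd(OAc)2 and SPhos.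

**22 from 21, 20 and 18.** The chloropyrone is taken back through O-methylation to 6-chloro-4-hydroxy-2-pyrone 21, this through decarboxylation to the pyrone-3-carboxylic acid 20, and 20 to two molecules of malonyl dichloride 18, which condense with each other to the acid chloride 19 before hydrolysis. All six carbons of 19 come from the two malonyl units, and one of them leaves as CO2. The C6 chlorine is the unused acid chloride of the second malonyl unit, so no separate halogenation is needed.

**17 from 14 through 16 and 15.** Only functional groups change: chloride from alcohol 16, alcohol from silyl ether 15, and the C5 methyl ether from naphthol 14. The naphthol is capped because its proton would quench 23. The cap is a methyl group because it is removed together with the others.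

**14 from 11 and 7 (the key disconnection).** The C7–C8 and C5–C6 bonds are cut, which dissolves ring B into a toluate (ring C with the ester as C5 and the methyl as C8) and an ynone (C6 and C7, with ring A and the oxygenated arm attached). Cutting the aryl–carbonyl bond instead would require the four-fold ortho-substituted ketone to form late. Cutting ring C would leave the contiguous substitution of ring B unsolved. Both precursors are monocyclic benzene derivatives. The forward step must give conjugate and not direct addition to the ynone, lateral and not ring metalation of 11, and acylation of the resulting allenolate (13) on the ester.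

**7 from 2 and 4, and these from 1 and 3.** The ynone is cut at the carbinol carbon–alkyne bond after an oxidation-level adjustment (alcohol 6). The acetylide 5 comes from silyl ether 4 of propargyl alcohol 3, and aldehyde 2 comes from formylation of 3,5-dimethoxytoluene 1. An aldehyde is chosen over an acid chloride because it cannot over-add.

**11 from 8 through 10.** The ester is cut to acid 10, and the methyl group of 10 is removed to give commercial 2,4,5-trimethoxybenzoic acid 8. The carboxylate and the C5 methoxy group of 8 flank the only position (C6) where the methyl is wanted, so directed ortho-metalation (dianion 9) and methylation should place it there.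

## Roads not taken

Alternative 1: ring C by aryne cycloaddition. The cut is at C1–C8a and C4–C4a. CsF would release an aryne on ring B from the silyl triflate A1, and 3-methoxyfuran A2 would add across it through its two α-carbons to give the oxygen-bridged dihydronaphthalene A3 (racemic).
- Merits: the conditions are mild, and the electron-rich ring C does not have to be carried through earlier steps.
- Weak points: neither partner is symmetrical. The aryne has methoxy on one side and hydrogen on the other, and the furan has its methoxy on one β-carbon. Little in a furan cycloaddition distinguishes the two orientations, and the wrong one leads to the 3-hydroxy isomer of 26. A3 still needs acid opening to a naphthol and oxidation to the quinone. The hard part, a benzene ring with five contiguous substituents (A1), is left unsolved.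
- Comparison: in mildness the alternative is the better road. The chosen plan sets against this that the oxygen pattern of ring C is fixed by commercial 8 and that ring B is assembled with its substituents in one step.

Alternative 2: aryne acyl-alkylation. The cut is at the C6–acyl and C7–CH2 bonds. CsF would generate the naphthalyne from A4, the enolate of β-keto ester A5 would add, and the aryl anion would attack the ketone and fragment to give arylacetate A6. No ring closes.
- Merits: both ring B substituents arrive in one operation. The orientation is naturally right, since the enolate carbon attacks the aryne carbon remote from the methoxy group. The arm arrives at the acid oxidation level, so no chloropyrone such as 22 is needed. In these respects it is as good as or better than the chosen plan.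
- Weak points: A4 is a fully built, silylated naphthalene that needs its own annulation and several steps. The aryl anion must attack a ketone shielded by two ortho groups, so plain α-arylation without insertion is a likely diversion. Ring D would then have to be grown from the acetate through the tricarbonyl chain that the aroyl group can trap.
- Comparison: the chosen plan makes the naphthalene and places both substituents in the same step from two benzene derivatives, and brings ring D in closed.

Alternative 3: ring C by carbene-catalysed umpolung. The cut is at C1–C2. A triazolium-derived carbene would turn the aldehyde of A7 into an acyl anion equivalent that adds to the ethoxy-bearing alkyne carbon of the neighbouring ynone, closing ring C as the ethoxyquinone A8.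
- Merits: the quinone appears at the correct oxidation level with the C2 oxygen placed unambiguously, without the (NH4)2Ce(NO3)6 oxidation. Here the alternative is better.
- Weak points: A7 is a hexasubstituted benzene carrying an aldehyde, an alkoxy-ynone, the hindered aroyl group and the pyranylmethyl arm side by side, with no evident short synthesis. The alkoxy-ynone is a push–pull alkyne that adds water and the free carbene readily. The acceptor carbon is the donor-substituted one and therefore a poor electrophile.
- Comparison: the chosen plan pays one oxidation step for precursors that are stable and each made in a few steps.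

Key step: step 7

Remark on the chemistry: 22 is not counted as a catalogue compound and is made from 18 in steps 11 to 13; step 11 consumes two molecules of 18 for each molecule of 20. The carbinol centre of 6 is formed racemic and removed in step 4, so no configuration has to be set anywhere.

## Route

Step 1
Reactants: 1 3,5-dimethoxytoluene
Product: 2 2,4-dimethoxy-6-methylbenzaldehyde
Conditions: POCl3, DMF, 0 to 80 °C; then ice water
Reagents that add atoms: N,N-dimethylformamide CN(C)C=O; water O
Why: Vilsmeier–Haack formylation; the site between the methyl and one methoxy group is para to the other methoxy group and less crowded than the site between the two methoxy groups, and is the established position of attack on this arene.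

Step 2
Reactants: 3 propargyl alcohol
Product: 4 triisopropyl(prop-2-yn-1-yloxy)silane
Conditions: TIPSCl, imidazole, CH2Cl2, 0 to 25 °C
Reagents that add atoms: chlorotriisopropylsilane CC(C)[Si](Cl)(C(C)C)C(C)C
Why: Standard silylation of a primary alcohol; the bulky silyl ether should survive alkyllithium, amide base and carbonate in steps 3 to 8.

Step 3
Reactants: 4 triisopropyl(prop-2-yn-1-yloxy)silane; 2 2,4-dimethoxy-6-methylbenzaldehyde
Product: 6 rac-1-(2,4-dimethoxy-6-methylphenyl)-4-(triisopropylsilyloxy)but-2-yn-1-ol, via lithium acetylide 5 (not isolated)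
Conditions: n-BuLi, THF, −78 °C; then 2, −78 to 0 °C; aq NH4Cl
Reagents that add atoms: none
Why: Deprotonation of the terminal alkyne and 1,2-addition of the acetylide to the aldehyde; the new carbinol centre is racemic and is erased in step 4.

Step 4
Reactants: 6 rac-1-(2,4-dimethoxy-6-methylphenyl)-4-(triisopropylsilyloxy)but-2-yn-1-ol
Product: 7 1-(2,4-dimethoxy-6-methylphenyl)-4-(triisopropylsilyloxy)but-2-yn-1-one
Conditions: MnO2, CH2Cl2, 25 °C
Reagents that add atoms: none
Why: MnO2 oxidation of a benzylic and propargylic alcohol to the ynone under neutral conditions that leave the silyl ether and the electron-rich ring untouched.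

Step 5
Reactants: 8 2,4,5-trimethoxybenzoic acid
Product: 10 3,4,6-trimethoxy-2-methylbenzoic acid, via dilithiated benzoate 9 (not isolated)
Conditions: s-BuLi (2.2 equiv), TMEDA, THF, −78 °C; then MeI, −78 to 25 °C; aq HCl
Reagents that add atoms: iodomethane CI
Why: Directed ortho-metalation of an unprotected benzoic acid; C6 of 8 is the only position ortho to the lithium carboxylate and is also ortho to the C5 methoxy group, so both directors act on the same hydrogen, and the aryllithium 9 is methylated on carbon.

Step 6
Reactants: 10 3,4,6-trimethoxy-2-methylbenzoic acid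
Product: 11 methyl 3,4,6-trimethoxy-2-methylbenzoate
Conditions: MeI, K2CO3, DMF, 25 °C
Reagents that add atoms: iodomethane CI
Why: O-alkylation of the carboxylate, which avoids nucleophilic attack on the carbonyl of a 2,6-disubstituted benzoic acid.

Step 7
Reactants: 11 methyl 3,4,6-trimethoxy-2-methylbenzoate; 7 1-(2,4-dimethoxy-6-methylphenyl)-4-(triisopropylsilyloxy)but-2-yn-1-one
Product: 14 (2,4-dimethoxy-6-methylphenyl)[1-hydroxy-5,6,8-trimethoxy-3-(triisopropylsilyloxymethyl)naphthalen-2-yl]methanone, via lithiated toluate 12 (not isolated), via allenolate adduct 13 (not isolated)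
Conditions: 11 (2.0 equiv), LiN(iPr)2 (2.1 equiv), THF, −78 °C; then 7 (1.0 equiv), −78 to 0 °C; aq NH4Cl
Reagents that add atoms: none
Why: Michael–Dieckmann benzannulation. The amide base removes a proton from the only benzylic methyl group of 11 to give 12, whose benzylic carbon (the future C8) adds to the alkyne carbon β to the ketone of 7 (C7), forming C7–C8 and the lithium allenolate 13. The allenolate carbon α to the ketone (C6) then attacks the ester carbonyl (C5) in a 6-exo-trig acylation that forms C5–C6 and closes ring B; loss of methoxide gives a 2-aroyl-4H-naphthalen-1-one, which is deprotonated at its doubly activated methylene by the second equivalent of 12 and appears after work-up as the naphthol, hydrogen-bonded to the aroyl oxygen. The closest known reaction type is the annulation of laterally lithiated ortho-toluates with acetylenic esters to give 1-naphthols. No stereocentre is formed. The step needs conjugate and not direct addition: the ketone of 7 is flanked by the methyl and methoxy groups of ring A and twisted out of reach, the β-carbon carries only a CH2 group, and the delocalised benzylic anion is a soft nucleophile. It also needs lateral and not ring metalation of 11, which the amide base secures because it is too weak to remove the ring hydrogen between the two methoxy groups. The orientation follows from the polarisation of the ynone, so the silyloxymethyl arm can only end on C7 and the aroyl group on C6.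

Step 8
Reactants: 14 (2,4-dimethoxy-6-methylphenyl)[1-hydroxy-5,6,8-trimethoxy-3-(triisopropylsilyloxymethyl)naphthalen-2-yl]methanone
Product: 15 (2,4-dimethoxy-6-methylphenyl)[1,5,6,8-tetramethoxy-3-(triisopropylsilyloxymethyl)naphthalen-2-yl]methanone
Conditions: MeI, Cs2CO3, DMF, 40 °C
Reagents that add atoms: iodomethane CI
Why: Williamson methylation; the caesium naphtholate breaks the hydrogen bond to the ketone and is alkylated on oxygen, removing the proton that would destroy the zinc reagent of step 14.

Step 9
Reactants: 15 (2,4-dimethoxy-6-methylphenyl)[1,5,6,8-tetramethoxy-3-(triisopropylsilyloxymethyl)naphthalen-2-yl]methanone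
Product: 16 (2,4-dimethoxy-6-methylphenyl)[3-(hydroxymethyl)-1,5,6,8-tetramethoxynaphthalen-2-yl]methanone
Conditions: TBAF, THF, 0 to 25 °C; aq NH4Cl
Reagents that add atoms: none
Why: Fluoride cleavage of the silyl ether; the hindered, twisted ketone should not hold the freed alcohol as a cyclic hemiketal.

Step 10
Reactants: 16 (2,4-dimethoxy-6-methylphenyl)[3-(hydroxymethyl)-1,5,6,8-tetramethoxynaphthalen-2-yl]methanone
Product: 17 [3-(chloromethyl)-1,5,6,8-tetramethoxynaphthalen-2-yl](2,4-dimethoxy-6-methylphenyl)methanone
Conditions: PPh3 and NCS premixed, THF, −20 °C; then 16, −20 to 25 °C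
Reagents that add atoms: N-chlorosuccinimide O=C1CCC(=O)N1Cl
Why: Appel-type chlorination of a primary benzylic alcohol by SN2 displacement of the alkoxyphosphonium ion; premixing keeps electrophilic chlorine away from the electron-rich rings.

Step 11
Reactants: 18 malonyl dichloride (2 equiv)
Product: 20 6-chloro-4-hydroxy-2-oxo-2H-pyran-3-carboxylic acid, via pyranone carbonyl chloride 19 (not isolated)
Conditions: neat, 25 °C, several days; then H2O, 1,4-dioxane, 0 to 25 °C
Reagents that add atoms: malonyl dichloride (second molecule of 18) O=C(Cl)CC(=O)Cl; water O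
Why: Known self-condensation of malonyl dichloride: the methylene carbon of one molecule is acylated by a second, and the enol oxygen of a remaining chlorocarbonyl group then closes the lactone, so that 19 contains all six carbons of the two molecules; cold water hydrolyses the acyl chloride faster than the ring C6 chloride and gives acid 20.

Step 12
Reactants: 20 6-chloro-4-hydroxy-2-oxo-2H-pyran-3-carboxylic acid
Product: 21 6-chloro-4-hydroxy-2H-pyran-2-one
Conditions: dry 1,4-dioxane, 90 °C, until gas evolution ends
Reagents that add atoms: none
Why: Thermal decarboxylation of a β-keto acid; the carboxyl group on C3 lies between the lactone carbonyl and the C4 enol and loses CO2 through the cyclic hydrogen-bonded transition state, and no base or nucleophile is present that could displace the C6 chloride.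

Step 13
Reactants: 21 6-chloro-4-hydroxy-2H-pyran-2-one
Product: 22 6-chloro-4-methoxy-2H-pyran-2-one
Conditions: Me2SO4, K2CO3, acetone, 25 °C
Reagents that add atoms: dimethyl sulfate COS(=O)(=O)OC
Why: O-methylation of a 4-hydroxy-2-pyrone under the standard sulfate and carbonate conditions, which favour the 4-methoxy-2-pyrone over the 2-methoxy-4-pyrone.

Step 14
Reactants: 17 [3-(chloromethyl)-1,5,6,8-tetramethoxynaphthalen-2-yl](2,4-dimethoxy-6-methylphenyl)methanone; 22 6-chloro-4-methoxy-2H-pyran-2-one
Product: 24 6-{[3-(2,4-dimethoxy-6-methylbenzoyl)-4,5,7,8-tetramethoxynaphthalen-2-yl]methyl}-4-methoxy-2H-pyran-2-one, via benzylzinc chloride 23 (not isolated)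
Conditions: Zn dust, LiCl, THF, 25 °C; then 22, Pd(OAc)2 (cat.), SPhos, THF, 25 °C
Reagents that add atoms: none
Why: Direct zinc insertion into a benzylic chloride in the presence of LiCl tolerates the diaryl ketone, and Negishi coupling then joins the benzylic carbon to pyrone C6; the C6 chloride is a vinylogous acyl chloride that adds readily to zerovalent palladium, and cross-couplings at C6 of 6-chloro-2-pyrones are established.

Step 15
Reactants: 24 6-{[3-(2,4-dimethoxy-6-methylbenzoyl)-4,5,7,8-tetramethoxynaphthalen-2-yl]methyl}-4-methoxy-2H-pyran-2-one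
Product: 25 6-(2,4-dimethoxy-6-methylbenzoyl)-2,5-dimethoxy-7-[(4-methoxy-2-oxo-2H-pyran-6-yl)methyl]naphthalene-1,4-dione
Conditions: (NH4)2Ce(NO3)6, MeCN/H2O, 0 °C
Reagents that add atoms: water O
Why: Oxidative demethylation of a para-dimethoxyarene by tetravalent cerium; ring C is the most electron-rich ring, water adds at its two para methoxy-bearing carbons and methanol leaves, whereas ring A (meta-dimethoxy, deactivated by the ketone), the C5 ether and the methoxypyrone cannot give a quinone. Any ortho-quinone regioisomer would give the same hydroxyquinone in step 16.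

Step 16
Reactants: 25 6-(2,4-dimethoxy-6-methylbenzoyl)-2,5-dimethoxy-7-[(4-methoxy-2-oxo-2H-pyran-6-yl)methyl]naphthalene-1,4-dione
Product: 26 6-(2,4-dihydroxy-6-methylbenzoyl)-2,5-dihydroxy-7-[(4-hydroxy-2-oxo-2H-pyran-6-yl)methyl]naphthalene-1,4-dione
Conditions: BBr3 (excess), CH2Cl2, −78 to 25 °C; then H2O
Reagents that add atoms: none
Why: Lewis-acid ether cleavage; BBr3 binds each ether oxygen (helped by chelation to the neighbouring carbonyl for the C5 ether and the ortho ether of ring A, and by the vinylogous ester character of the quinone and pyrone ethers), bromide removes the methyl groups by SN2, and aqueous work-up hydrolyses the borates.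

## Compound list

1 | 3,5-dimethoxytoluene | Cc1cc(OC)cc(OC)c1 | starting material
2 | 2,4-dimethoxy-6-methylbenzaldehyde | Cc1cc(OC)cc(OC)c1C=O | intermediate
3 | propargyl alcohol (prop-2-yn-1-ol) | C#CCO | starting material
4 | triisopropyl(prop-2-yn-1-yloxy)silane | C#CCO[Si](C(C)C)(C(C)C)C(C)C | intermediate
5 | [3-(triisopropylsilyloxy)prop-1-yn-1-yl]lithium | [Li]C#CCO[Si](C(C)C)(C(C)C)C(C)C | intermediate
6 | rac-1-(2,4-dimethoxy-6-methylphenyl)-4-(triisopropylsilyloxy)but-2-yn-1-ol | Cc1cc(OC)cc(OC)c1C(O)C#CCO[Si](C(C)C)(C(C)C)C(C)C | intermediate
7 | 1-(2,4-dimethoxy-6-methylphenyl)-4-(triisopropylsilyloxy)but-2-yn-1-one | Cc1cc(OC)cc(OC)c1C(=O)C#CCO[Si](C(C)C)(C(C)C)C(C)C | intermediate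
8 | 2,4,5-trimethoxybenzoic acid | COc1cc(OC)c(C(=O)O)cc1OC | starting material
9 | lithium 2-lithio-3,4,6-trimethoxybenzoate | [Li]c1c(C(=O)O[Li])c(OC)cc(OC)c1OC | intermediate
10 | 3,4,6-trimethoxy-2-methylbenzoic acid | Cc1c(C(=O)O)c(OC)cc(OC)c1OC | intermediate
11 | methyl 3,4,6-trimethoxy-2-methylbenzoate | COC(=O)c1c(C)c(OC)c(OC)cc1OC | intermediate
12 | methyl 2-(lithiomethyl)-3,4,6-trimethoxybenzoate | [Li]Cc1c(OC)c(OC)cc(OC)c1C(=O)OC | intermediate
13 | lithium allenolate from conjugate addition of 12 to 7 (methyl 2-[4-(2,4-dimethoxy-6-methylphenyl)-4-lithiooxy-2-(triisopropylsilyloxymethyl)buta-2,3-dien-1-yl]-3,4,6-trimethoxybenzoate) | COC(=O)c1c(OC)cc(OC)c(OC)c1CC(CO[Si](C(C)C)(C(C)C)C(C)C)=C=C(O[Li])c1c(C)cc(OC)cc1OC | intermediate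
14 | (2,4-dimethoxy-6-methylphenyl)[1-hydroxy-5,6,8-trimethoxy-3-(triisopropylsilyloxymethyl)naphthalen-2-yl]methanone | Cc1cc(OC)cc(OC)c1C(=O)c1c(CO[Si](C(C)C)(C(C)C)C(C)C)cc2c(OC)c(OC)cc(OC)c2c1O | intermediate
15 | (2,4-dimethoxy-6-methylphenyl)[1,5,6,8-tetramethoxy-3-(triisopropylsilyloxymethyl)naphthalen-2-yl]methanone | Cc1cc(OC)cc(OC)c1C(=O)c1c(CO[Si](C(C)C)(C(C)C)C(C)C)cc2c(OC)c(OC)cc(OC)c2c1OC | intermediate
16 | (2,4-dimethoxy-6-methylphenyl)[3-(hydroxymethyl)-1,5,6,8-tetramethoxynaphthalen-2-yl]methanone | Cc1cc(OC)cc(OC)c1C(=O)c1c(CO)cc2c(OC)c(OC)cc(OC)c2c1OC | intermediate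
17 | [3-(chloromethyl)-1,5,6,8-tetramethoxynaphthalen-2-yl](2,4-dimethoxy-6-methylphenyl)methanone | Cc1cc(OC)cc(OC)c1C(=O)c1c(CCl)cc2c(OC)c(OC)cc(OC)c2c1OC | intermediate
18 | malonyl dichloride | O=C(Cl)CC(=O)Cl | starting material
19 | 6-chloro-4-hydroxy-2-oxo-2H-pyran-3-carbonyl chloride | O=C(Cl)c1c(O)cc(Cl)oc1=O | intermediate
20 | 6-chloro-4-hydroxy-2-oxo-2H-pyran-3-carboxylic acid | O=C(O)c1c(O)cc(Cl)oc1=O | intermediate
21 | 6-chloro-4-hydroxy-2H-pyran-2-one | Oc1cc(Cl)oc(=O)c1 | intermediate
22 | 6-chloro-4-methoxy-2H-pyran-2-one | COc1cc(Cl)oc(=O)c1 | intermediate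
23 | {[3-(2,4-dimethoxy-6-methylbenzoyl)-4,5,7,8-tetramethoxynaphthalen-2-yl]methyl}zinc chloride | Cc1cc(OC)cc(OC)c1C(=O)c1c(C[Zn]Cl)cc2c(OC)c(OC)cc(OC)c2c1OC | intermediate
24 | 6-{[3-(2,4-dimethoxy-6-methylbenzoyl)-4,5,7,8-tetramethoxynaphthalen-2-yl]methyl}-4-methoxy-2H-pyran-2-one | Cc1cc(OC)cc(OC)c1C(=O)c1c(Cc2cc(OC)cc(=O)o2)cc2c(OC)c(OC)cc(OC)c2c1OC | intermediate
25 | 6-(2,4-dimethoxy-6-methylbenzoyl)-2,5-dimethoxy-7-[(4-methoxy-2-oxo-2H-pyran-6-yl)methyl]naphthalene-1,4-dione | Cc1cc(OC)cc(OC)c1C(=O)c1c(Cc2cc(OC)cc(=O)o2)cc2c(c1OC)C(=O)C=C(OC)C2=O | intermediate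
26 | 6-(2,4-dihydroxy-6-methylbenzoyl)-2,5-dihydroxy-7-[(4-hydroxy-2-oxo-2H-pyran-6-yl)methyl]naphthalene-1,4-dione | Cc1cc(O)cc(O)c1C(=O)c1c(Cc2cc(O)cc(=O)o2)cc2c(c1O)C(=O)C=C(O)C2=O | target

## Step count and least certain steps

Total: 16 steps. Longest linear sequence: 10 steps (steps 1, 3, 4, 7, 8, 9, 10, 14, 15, 16; the branch that starts with step 2 is equally long).

**Step 7 (key step).** The most likely failures are direct addition of the benzylic anion to the ketone carbonyl, proton transfer from the propargylic CH2 of 7 to the anion with isomerisation of the ynone, and self-condensation of the toluate anion before the acceptor is consumed. The fallback runs the annulation with an acetylenic ester, where it is best precedented, and attaches ring A afterwards. It sets out from 4 and 11 (with 1 as the source of ring A) and comes back to the route at 15. Compound 4 would be lithiated and acylated with methyl chloroformate to methyl 4-(triisopropylsilyloxy)but-2-ynoate F1. Annulation of F1 with 12 should give methyl 1-hydroxy-5,6,8-trimethoxy-3-(triisopropylsilyloxymethyl)naphthalene-2-carboxylate F2, and methylation (MeI, Cs2CO3) would give methyl 1,5,6,8-tetramethoxy-3-(triisopropylsilyloxymethyl)naphthalene-2-carboxylate F3. LiAlH4 would reduce the hindered ester to [1,5,6,8-tetramethoxy-3-(triisopropylsilyloxymethyl)naphthalen-2-yl]methanol F4, and MnO2 would oxidise this to 1,5,6,8-tetramethoxy-3-(triisopropylsilyloxymethyl)naphthalene-2-carbaldehyde F5. 2-Bromo-1,5-dimethoxy-3-methylbenzene F6, from 1 and N-bromosuccinimide, would be converted to the aryllithium with n-BuLi and added to F5 to give racemic (2,4-dimethoxy-6-methylphenyl)[1,5,6,8-tetramethoxy-3-(triisopropylsilyloxymethyl)naphthalen-2-yl]methanol F7, and Dess–Martin oxidation of F7 would return 15.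

**Step 5.** Metalation may take place between the two methoxy groups instead of next to the carboxylate, the alkyllithium may displace the methoxy group ortho to the carboxylate, or the product may be metalated on its new methyl group and methylated again. The fallback replaces metalation by electrophilic substitution. It sets out from 2 and comes back to the route at 10. Baeyer–Villiger oxidation of 2 with mCPBA would give 2,4-dimethoxy-6-methylphenyl formate F8, and aqueous NaOH in methanol followed by acid would give 2,4-dimethoxy-6-methylphenol F9. Methylation (MeI, K2CO3) would give 1,2,5-trimethoxy-3-methylbenzene F10. Vilsmeier–Haack formylation, directed to the position between the methyl and a methoxy group as in step 1, should give 3,4,6-trimethoxy-2-methylbenzaldehyde F11, and Pinnick oxidation (NaClO2, NaH2PO4, 2-methylbut-2-ene) would give 10.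

**Step 14.** Homocoupling of the benzylic halide during zinc insertion, addition–elimination or ring opening at the chloropyrone instead of clean oxidative addition, and a short supply of 22 are the main risks. The supply could fail through hydrolytic loss of the C6 chloride in step 11 or methylation on the ring carbonyl oxygen in step 13. The fallback builds ring D on the arm from a dioxinone-masked chain and closes it under neutral thermal conditions, so that no free tricarbonyl chain is exposed to base at ambient temperature next to the aroyl group. It sets out from 17 and comes back to the route at 24. Hydroxycarbonylation of 17 (PdCl2(PPh3)2, CO, K2CO3, aqueous THF) would give 2-[3-(2,4-dimethoxy-6-methylbenzoyl)-4,5,7,8-tetramethoxynaphthalen-2-yl]acetic acid F12. 1,1'-Carbonyldiimidazole would convert F12 to 2-[3-(2,4-dimethoxy-6-methylbenzoyl)-4,5,7,8-tetramethoxynaphthalen-2-yl]-1-(1H-imidazol-1-yl)ethan-1-one F13. The lithium dienolate generated from commercial 2,2,6-trimethyl-4H-1,3-dioxin-4-one and LiN(SiMe3)2 (excess, −78 °C) would be acylated by F13 to give 6-{3-[3-(2,4-dimethoxy-6-methylbenzoyl)-4,5,7,8-tetramethoxynaphthalen-2-yl]-2-oxopropyl}-2,2-dimethyl-4H-1,3-dioxin-4-one F14. Heating F14 in toluene would release the acylketene, which should close to 6-{[3-(2,4-dimethoxy-6-methylbenzoyl)-4,5,7,8-tetramethoxynaphthalen-2-yl]methyl}-4-hydroxy-2H-pyran-2-one F15, and Me2SO4 with K2CO3 in acetone would give 24.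

**Step 16.** Cleavage of the pyrone ether and of the para ether of ring A may remain incomplete, or the quinone may suffer addition of hydrogen bromide or decomposition under the Lewis acid. The fallback reverses the order of demethylation and oxidation, so that no quinone meets the Lewis acid and (NH4)2Ce(NO3)6 is not needed. It sets out from 24 and comes back to the route at 26. BBr3 would cleave all seven ethers of 24 to give 6-{[3-(2,4-dihydroxy-6-methylbenzoyl)-4,5,7,8-tetrahydroxynaphthalen-2-yl]methyl}-4-hydroxy-2H-pyran-2-one F16, and the 1,2,4-trihydroxy ring C of F16 should be oxidised by air in aqueous buffer to the hydroxyquinone 26.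

## Further compounds

F1 | step 7 | methyl 4-(triisopropylsilyloxy)but-2-ynoate | COC(=O)C#CCO[Si](C(C)C)(C(C)C)C(C)C
F2 | step 7 | methyl 1-hydroxy-5,6,8-trimethoxy-3-(triisopropylsilyloxymethyl)naphthalene-2-carboxylate | COC(=O)c1c(CO[Si](C(C)C)(C(C)C)C(C)C)cc2c(OC)c(OC)cc(OC)c2c1O
F3 | step 7 | methyl 1,5,6,8-tetramethoxy-3-(triisopropylsilyloxymethyl)naphthalene-2-carboxylate | COC(=O)c1c(CO[Si](C(C)C)(C(C)C)C(C)C)cc2c(OC)c(OC)cc(OC)c2c1OC
F4 | step 7 | [1,5,6,8-tetramethoxy-3-(triisopropylsilyloxymethyl)naphthalen-2-yl]methanol | OCc1c(CO[Si](C(C)C)(C(C)C)C(C)C)cc2c(OC)c(OC)cc(OC)c2c1OC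
F5 | step 7 | 1,5,6,8-tetramethoxy-3-(triisopropylsilyloxymethyl)naphthalene-2-carbaldehyde | O=Cc1c(CO[Si](C(C)C)(C(C)C)C(C)C)cc2c(OC)c(OC)cc(OC)c2c1OC
F6 | step 7 | 2-bromo-1,5-dimethoxy-3-methylbenzene | Cc1cc(OC)cc(OC)c1Br
F7 | step 7 | rac-(2,4-dimethoxy-6-methylphenyl)[1,5,6,8-tetramethoxy-3-(triisopropylsilyloxymethyl)naphthalen-2-yl]methanol | Cc1cc(OC)cc(OC)c1C(O)c1c(CO[Si](C(C)C)(C(C)C)C(C)C)cc2c(OC)c(OC)cc(OC)c2c1OC
F8 | step 5 | 2,4-dimethoxy-6-methylphenyl formate | Cc1cc(OC)cc(OC)c1OC=O
F9 | step 5 | 2,4-dimethoxy-6-methylphenol | Cc1cc(OC)cc(OC)c1O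
F10 | step 5 | 1,2,5-trimethoxy-3-methylbenzene | Cc1cc(OC)cc(OC)c1OC
F11 | step 5 | 3,4,6-trimethoxy-2-methylbenzaldehyde | Cc1c(C=O)c(OC)cc(OC)c1OC
F12 | step 14 | 2-[3-(2,4-dimethoxy-6-methylbenzoyl)-4,5,7,8-tetramethoxynaphthalen-2-yl]acetic acid | Cc1cc(OC)cc(OC)c1C(=O)c1c(CC(=O)O)cc2c(OC)c(OC)cc(OC)c2c1OC
F13 | step 14 | 2-[3-(2,4-dimethoxy-6-methylbenzoyl)-4,5,7,8-tetramethoxynaphthalen-2-yl]-1-(1H-imidazol-1-yl)ethan-1-one | Cc1cc(OC)cc(OC)c1C(=O)c1c(CC(=O)n2ccnc2)cc2c(OC)c(OC)cc(OC)c2c1OC
F14 | step 14 | 6-{3-[3-(2,4-dimethoxy-6-methylbenzoyl)-4,5,7,8-tetramethoxynaphthalen-2-yl]-2-oxopropyl}-2,2-dimethyl-4H-1,3-dioxin-4-one | Cc1cc(OC)cc(OC)c1C(=O)c1c(CC(=O)CC2=CC(=O)OC(C)(C)O2)cc2c(OC)c(OC)cc(OC)c2c1OC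
F15 | step 14 | 6-{[3-(2,4-dimethoxy-6-methylbenzoyl)-4,5,7,8-tetramethoxynaphthalen-2-yl]methyl}-4-hydroxy-2H-pyran-2-one | Cc1cc(OC)cc(OC)c1C(=O)c1c(Cc2cc(O)cc(=O)o2)cc2c(OC)c(OC)cc(OC)c2c1OC
F16 | step 16 | 6-{[3-(2,4-dihydroxy-6-methylbenzoyl)-4,5,7,8-tetrahydroxynaphthalen-2-yl]methyl}-4-hydroxy-2H-pyran-2-one | Cc1cc(O)cc(O)c1C(=O)c1c(Cc2cc(O)cc(=O)o2)cc2c(O)c(O)cc(O)c2c1O
A1 | alternative 1 | 3-(2,4-dimethoxy-6-methylbenzoyl)-2-methoxy-4-[(4-methoxy-2-oxo-2H-pyran-6-yl)methyl]-6-(trimethylsilyl)phenyl trifluoromethanesulfonate | Cc1cc(OC)cc(OC)c1C(=O)c1c(Cc2cc(OC)cc(=O)o2)cc([Si](C)(C)C)c(OS(=O)(=O)C(F)(F)F)c1OC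
A2 | alternative 1 | 3-methoxyfuran | COc1ccoc1
A3 | alternative 1 | rac-6-(2,4-dimethoxy-6-methylbenzoyl)-2,5-dimethoxy-7-[(4-methoxy-2-oxo-2H-pyran-6-yl)methyl]-1,4-dihydro-1,4-epoxynaphthalene (one enantiomer drawn) | [C@H]1(O2)C(OC)=C[C@@H]2c2c(OC)c(C(=O)c3c(C)cc(OC)cc3OC)c(Cc3cc(OC)cc(=O)o3)cc12
A4 | alternative 2 | 4,5,7,8-tetramethoxy-3-(trimethylsilyl)naphthalen-2-yl trifluoromethanesulfonate | COc1cc(OC)c2c(OC)c([Si](C)(C)C)c(OS(=O)(=O)C(F)(F)F)cc2c1OC
A5 | alternative 2 | methyl 3-(2,4-dimethoxy-6-methylphenyl)-3-oxopropanoate | COC(=O)CC(=O)c1c(C)cc(OC)cc1OC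
A6 | alternative 2 | methyl 2-[3-(2,4-dimethoxy-6-methylbenzoyl)-4,5,7,8-tetramethoxynaphthalen-2-yl]acetate | COC(=O)Cc1cc2c(OC)c(OC)cc(OC)c2c(OC)c1C(=O)c1c(C)cc(OC)cc1OC
A7 | alternative 3 | 4-(2,4-dimethoxy-6-methylbenzoyl)-2-(3-ethoxyprop-2-ynoyl)-3-methoxy-5-[(4-methoxy-2-oxo-2H-pyran-6-yl)methyl]benzaldehyde | CCOC#CC(=O)c1c(OC)c(C(=O)c2c(C)cc(OC)cc2OC)c(Cc2cc(OC)cc(=O)o2)cc1C=O
A8 | alternative 3 | 6-(2,4-dimethoxy-6-methylbenzoyl)-2-ethoxy-5-methoxy-7-[(4-methoxy-2-oxo-2H-pyran-6-yl)methyl]naphthalene-1,4-dione | CCOC1=CC(=O)c2c(OC)c(C(=O)c3c(C)cc(OC)cc3OC)c(Cc3cc(OC)cc(=O)o3)cc2C1=O
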